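**Retrosynthetic overview**

1. Chiral pool: D‑malic acid (1) gives dioxolanone acid 2, which carries C4 (R). (S)‑β‑Citronellene (3) gives aldehyde 4 and then Z‑alkenyl iodide 5, which carries C10 (S).
2. Key disconnection C5–C6: photochemical Ni/Ir decarboxylative alkenylation, 2 + 5 → 6.
3. East piece: 3‑bromofuran (7) + silylated chloropentyne 8 → alkyne 9 → E‑alkenylboronate 10 (sets C13=C14).
4. Disconnection C12–C13: oxidative Heck vinylation of the vinyl group of 6 with 10 → 11 (sets E‑C11=C12).
5. Ring order: the furan is bought; the tetronic acid is the only ring made and is closed last (11 → 12) by Claisen acylation/lactonisation on the dioxolanone.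

Assumption: numbering is lactone C1(=O), C2(Me), C3(OH), C4(H), chain C5–C17; the SMILES is read as 4R, 6Z, 10S, 11E, 13E; compounds 1, 3, 7 and 8 are taken as catalogue items.

**Route**

Step 1
Reactants: 1, D‑malic acid [(R)‑2‑hydroxybutanedioic acid]
Product: 2, (R)‑2‑(2,2‑dimethyl‑5‑oxo‑1,3‑dioxolan‑4‑yl)acetic acid
Conditions: 2,2‑dimethoxypropane (excess), p‑TsOH·H2O (2 mol %), rt; crystallise
Reagents that add atoms: 2,2‑dimethoxypropane, COC(C)(C)OC
Why: Acid‑catalysed acetonide formation engages only the α‑hydroxy acid as the five‑membered dioxolanone and leaves the β‑CO2H free, without touching the stereocentre (R retained).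

Step 2
Reactants: 3, (S)‑β‑citronellene [(S)‑3,7‑dimethylocta‑1,6‑diene]
Product: 4, (S)‑4‑methylhex‑5‑enal
Conditions: O3 (ca. 1 equiv, Sudan Red 7B end‑point), CH2Cl2, −78 °C; then PPh3, −78 °C → rt
Reagents that add atoms: ozone, [O-][O+]=O
Why: Chemoselective Criegee ozonolysis, because the electron‑rich trisubstituted alkene reacts far faster than the monosubstituted vinyl group; the stereocentre is not involved.

Step 3
Reactants: 4, (S)‑4‑methylhex‑5‑enal
Product: 5, (3S,6Z)‑7‑iodo‑3‑methylocta‑1,6‑diene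
Conditions: EtPPh3I, n‑BuLi, THF, 0 °C; I2, −78 °C; NaHMDS, −20 °C; then 4, −78 → −20 °C
Reagents that add atoms: ethyltriphenylphosphonium iodide, CC[P+](c1ccccc1)(c1ccccc1)c1ccccc1.[I-]; iodine, II
Why: Zhao α‑iodoethylidene Wittig olefination, where the non‑stabilised iodo‑ylide gives the (Z)‑2‑iodo‑2‑alkene (I cis to the chain, typically ≥10:1) and so fixes the C6=C7 geometry.

Step 4 (key step)
Reactants: 2, (R)‑2‑(2,2‑dimethyl‑5‑oxo‑1,3‑dioxolan‑4‑yl)acetic acid (1.5 equiv); 5, (3S,6Z)‑7‑iodo‑3‑methylocta‑1,6‑diene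
Product: 6, (R)‑5‑[(2Z,6S)‑2,6‑dimethylocta‑2,7‑dien‑1‑yl]‑2,2‑dimethyl‑1,3‑dioxolan‑4‑one
Conditions: Ir[dF(CF3)ppy]2(dtbbpy)PF6 (2 mol %), NiCl2·glyme (10 mol %), dtbbpy (12 mol %), Cs2CO3 (1.5 equiv), dry degassed DMSO, 450 nm LEDs, 25 °C
Reagents that add atoms: none (CO2 and iodide are lost)
Why: Proposed new method: direct Ni/photoredox decarboxylative C(sp3)–C(sp2) alkenylation on a substrate class where it has not been shown (a free, non‑stabilised primary acid whose radical is β‑oxygenated and sits on a base‑labile chiral dioxolanone, joined to an all‑alkyl (Z)‑2‑iodo‑2‑alkene); reasoning: *Ir(III) (about +1.2 V) oxidises the caesium carboxylate of 2, CO2 loss gives the primary C5 radical (β‑alkoxy C–O scission is slow and C4 is not the radical carbon), Ni(0)/dtbbpy adds the C(sp2)–I bond of 5 with retention, radical capture gives an alkyl(alkenyl)Ni(III) species whose reductive elimination forms C5–C6 with the Z geometry intact, Ir(II) reduces Ni(I) to close both cycles, and the sensitiser triplet energy (about 60 kcal/mol) is too low to isomerise isolated alkenes; closest known reaction type: metallaphotoredox decarboxylative vinylation of α‑amino and α‑oxy acids with vinyl halides.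

Step 5
Reactants: 7, 3‑bromofuran; 8, (5‑chloropent‑1‑yn‑1‑yl)trimethylsilane
Product: 9, 3‑(pent‑4‑yn‑1‑yl)furan
Conditions: 8, Mg, THF, reflux; then 7, NiCl2(dppp) (3 mol %), THF, 0 → 50 °C; then K2CO3, MeOH, rt (one pot)
Reagents that add atoms: none (Br, Cl and SiMe3 are lost)
Why: Kumada–Corriu C(sp2)–C(sp3) coupling of the 3‑furyl bromide with a primary alkyl Grignard (dppp suppresses β‑H elimination), followed by in‑flask protodesilylation of the alkynylsilane that masked the acidic C–H.

Step 6
Reactants: 9, 3‑(pent‑4‑yn‑1‑yl)furan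
Product: 10, (E)‑2‑[5‑(furan‑3‑yl)‑2‑methylpent‑1‑en‑1‑yl]‑4,4,5,5‑tetramethyl‑1,3,2‑dioxaborolane
Conditions: AlMe3 (2.5 equiv), Cp2ZrCl2 (20 mol %), CH2Cl2, 0 °C → rt; strip excess AlMe3; MeOBpin (3 equiv), THF, −78 °C → rt
Reagents that add atoms: trimethylaluminium, C[Al](C)C; 2‑methoxy‑4,4,5,5‑tetramethyl‑1,3,2‑dioxaborolane, COB1OC(C)(C)C(C)(C)O1
Why: Negishi Zr‑catalysed carboalumination adds Me and Al syn with Me on the internal carbon, and Al→B transmetalation with retention gives the (E)‑alkenylboronate that defines C13=C14.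

Step 7
Reactants: 6, (R)‑5‑[(2Z,6S)‑2,6‑dimethylocta‑2,7‑dien‑1‑yl]‑2,2‑dimethyl‑1,3‑dioxolan‑4‑one; 10, the (E)‑alkenylboronate (1.5 equiv)
Product: 11, (R)‑5‑[(2Z,6S,7E,9E)‑13‑(furan‑3‑yl)‑2,6,10‑trimethyltrideca‑2,7,9‑trien‑1‑yl]‑2,2‑dimethyl‑1,3‑dioxolan‑4‑one
Conditions: Pd(OAc)2/1,2‑bis(phenylsulfinyl)ethane (10 mol %), benzoquinone (2 equiv), AcOH (4 equiv), dioxane, rt → 40 °C
Reagents that add atoms: none (Bpin and one vinylic H are lost)
Why: Pd(II)/sulfoxide oxidative Heck vinylation, in which transmetalation of 10, syn insertion at the CH2 terminus of the vinyl group and syn β‑H elimination give the E‑C11=C12 alkene, while the sulfoxide/quinone system suppresses Pd–H isomerisation so C10 and the other alkenes are retained.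

Step 8
Reactants: 11, the dioxolanone tetraene
Product: 12, Episarcotin A [(R)‑5‑[(2Z,6S,7E,9E)‑13‑(furan‑3‑yl)‑2,6,10‑trimethyltrideca‑2,7,9‑trien‑1‑yl]‑4‑hydroxy‑3‑methylfuran‑2(5H)‑one]
Conditions: ethyl propanoate (3.2 equiv), LDA (3.0 equiv), THF, −78 °C; add 11, −78 → 0 °C; then aq. citric acid to pH 3, 0 °C → rt
Reagents that add atoms: ethyl propanoate, CCC(=O)OCC
Why: Claisen acylation of the propanoate enolate by the activated dioxolanone carbonyl releases acetone and the C4 alkoxide, which lactonises onto the ester (Dieckmann‑type tetronic acid annulation) without breaking any bond at C4, so R is carried through.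

**Compound list**

1 | D‑malic acid, (R)‑2‑hydroxybutanedioic acid | O[C@H](CC(=O)O)C(=O)O | starting material
2 | (R)‑2‑(2,2‑dimethyl‑5‑oxo‑1,3‑dioxolan‑4‑yl)acetic acid | CC1(C)O[C@H](CC(=O)O)C(=O)O1 | intermediate
3 | (S)‑β‑citronellene, (S)‑3,7‑dimethylocta‑1,6‑diene | CC(C)=CCC[C@H](C)C=C | starting material
4 | (S)‑4‑methylhex‑5‑enal | O=CCC[C@H](C)C=C | intermediate
5 | (3S,6Z)‑7‑iodo‑3‑methylocta‑1,6‑diene | C/C(I)=C/CC[C@H](C)C=C | intermediate
6 | (R)‑5‑[(2Z,6S)‑2,6‑dimethylocta‑2,7‑dien‑1‑yl]‑2,2‑dimethyl‑1,3‑dioxolan‑4‑one | CC1(C)O[C@H](C/C(C)=C\CC[C@H](C)C=C)C(=O)O1 | intermediate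
7 | 3‑bromofuran | Brc1ccoc1 | starting material
8 | (5‑chloropent‑1‑yn‑1‑yl)trimethylsilane | C[Si](C)(C)C#CCCCCl | starting material
9 | 3‑(pent‑4‑yn‑1‑yl)furan | C#CCCCc1ccoc1 | intermediate
10 | (E)‑2‑[5‑(furan‑3‑yl)‑2‑methylpent‑1‑en‑1‑yl]‑4,4,5,5‑tetramethyl‑1,3,2‑dioxaborolane | C/C(CCCc1ccoc1)=C\B1OC(C)(C)C(C)(C)O1 | intermediate
11 | (R)‑5‑[(2Z,6S,7E,9E)‑13‑(furan‑3‑yl)‑2,6,10‑trimethyltrideca‑2,7,9‑trien‑1‑yl]‑2,2‑dimethyl‑1,3‑dioxolan‑4‑one | CC1(C)O[C@H](C/C(C)=C\CC[C@H](C)/C=C/C=C(\C)CCCc2ccoc2)C(=O)O1 | intermediate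
12 | Episarcotin A | CC1=C(O)[C@@H](C/C(C)=C\CC[C@H](C)/C=C/C=C(\C)CCCc2ccoc2)OC1=O | target

**Step count**

Total steps: 8. Longest linear sequence: 5 (steps 2, 3, 4, 7, 8, from 3 to 12).

**Three steps most likely to fail**

- **Step 4 (proposed new step).** Risks are slow oxidation of the non‑stabilised primary carboxylate, competing Ni‑mediated C–O coupling to the enol ester, and base lability of the dioxolanone. Fallback (known chemistry): switch to the reductive redox‑active‑ester manifold. Make the N‑hydroxyphthalimide ester of 2 (NHPI, DIC) and couple it with 5 by the established Ni‑electrocatalytic decarboxylative alkenylation (NiCl2/bpy, Ag‑nanoparticle‑coated cathode, Mg anode, DMF, constant current). This adds one step.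
- **Step 7.** Risks are Pd(II) palladation of the furan C2–H, 5‑exo carbopalladation onto C6=C7, and a sluggish reaction of the β,β‑disubstituted boronate. Fallback: abandon the C–H/oxidative coupling for two pre‑functionalised partners. Convert the vinyl group of 6 to its (E)‑alkenyl‑Bpin by Pd‑catalysed boryl‑Heck (catBCl, Et3N; then pinacol), and Suzuki–Miyaura couple it with the (E)‑alkenyl iodide obtained from 9 by carboalumination with I2 quench. This adds one step.
- **Step 8.** Risks are partial epimerisation at C4 through enolisation of the dioxolanone by the ester enolate, incomplete lactonisation, and acid sensitivity of the furan and diene on work‑up. Fallback: the stepwise O‑acyl α‑hydroxy ester route. Open 11 with K2CO3/MeOH to the methyl α‑hydroxy ester, O‑propionylate (EtCOCl, pyridine), and close by LiHMDS Dieckmann cyclisation at −78 °C. This adds two steps.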